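**Plan**
- Retrosynthetic cuts, in order: the C3–O ester bond (acid 25 + alcohol 19); C7=C11 (acetone aldol/dehydration) and C9–O (Rubottom); C14 back to CHO; C6–C7 and C5–C10 together in one Diels–Alder step, which opens both rings to an acyclic trienal; finally C3–C4 (crotylation).
- Enabling feature: in ring B the C8 carbonyl lies 1,4 to the quaternary C5, which carries a one-carbon group (C14) and is joined to C10 by ring A's four-carbon bridge C1–C4. This is the retron of a [4+2] between a 2-silyloxydiene (C7=C8–C9=C10) and a 2-substituted acrolein (C5=C6, C14 = CHO) tethered through C1–C4.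
- Forward order: the chain is assembled from 4-silyloxybutanal (C10, C1–C3), a crotyl unit (C4, C5, C14, C15), formaldehyde (C6) and an acetonyl ylide (C7–C9). One cycloaddition then closes ring B and, through the shared C5–C10 bond, ring A. C14 is reduced to methyl, C9 is oxygenated, C11–C13 are added and the ester is attached last.
- Stereochemistry: C3/C4 come from a Brown (Z)-crotylboration. C5/C10 come from the endo (formyl), chair-tether transition state with the C3/C4 substituents equatorial. C9 comes from α-face epoxidation anti to the axial C14 methyl. Both Z-alkenes of the side chain come from angelic acid and from the ring of 3-methylfuran-2(5H)-one.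
- Helpers removed later: CHO at C14 (dienophile activation), OTBS at C8 (diene donor, then the C9 oxygenation handle), PMB at O3, TBS at O9.

Key step: step 8

Remark: 4-[(tert-butyldimethylsilyl)oxy]butanal, 3-methylfuran-2(5H)-one and angelic acid are taken as purchased; atom numbers are those of the eremophilane skeleton (ring A = C1–C5 and C10, ring B = C5–C10, C14 on C5, C15 on C4, C11–C13 on C7), and the descriptors are CIP descriptors in that numbering.

**Step 1**
Reactants: 1 4-[(tert-butyldimethylsilyl)oxy]butanal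
Product: 3 (4R,5R)-1-[(tert-butyldimethylsilyl)oxy]-5-methylhept-6-en-4-ol, via borinate ester 2 (not isolated)
Conditions: cis-but-2-ene, KOtBu, n-BuLi, THF, −78 → −45 °C; (−)-Ipc2BOMe (from (+)-α-pinene), −78 °C; BF3·OEt2; 1, −78 °C; NaOH, H2O2, 0 °C → rt
Reagents that add atoms: cis-but-2-ene, C/C=C\C (delivered as (Z)-crotyl-B(Ipc)2)
Why: Brown crotylboration through a closed chair (Zimmerman–Traxler) transition state, in which the Z geometry of the crotylborane gives the syn relation of the C3 hydroxyl and C15, and the isopinocampheyl groups from (+)-α-pinene direct attack to the Si face of the aldehyde, which should set 3R,4R.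

**Step 2**
Reactants: 3 (4R,5R)-1-[(tert-butyldimethylsilyl)oxy]-5-methylhept-6-en-4-ol
Product: 4 tert-butyl{[(4R,5R)-4-[(4-methoxybenzyl)oxy]-5-methylhept-6-en-1-yl]oxy}dimethylsilane
Conditions: NaH, PMBCl, Bu4NI (cat.), THF/DMF, 0 °C → rt
Reagents that add atoms: 4-methoxybenzyl chloride, COc1ccc(CCl)cc1
Why: Williamson etherification of the sodium alkoxide with the benzylic chloride, which leaves the C3–O bond and hence the configuration untouched.

**Step 3**
Reactants: 4 tert-butyl{[(4R,5R)-4-[(4-methoxybenzyl)oxy]-5-methylhept-6-en-1-yl]oxy}dimethylsilane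
Product: 5 (3R,4R)-7-[(tert-butyldimethylsilyl)oxy]-4-[(4-methoxybenzyl)oxy]-3-methylheptanal
Conditions: PdCl2(PhCN)2 (12 mol%), CuCl2·2H2O (12 mol%), AgNO2 (6 mol%), O2 (1 atm), tBuOH/MeNO2, rt
Reagents that add atoms: dioxygen, O=O (oxygen delivered through the nitrite co-catalyst)
Why: nitrite-modified, aldehyde-selective (anti-Markovnikov) Wacker oxidation of the terminal alkene, the homoallylic ether oxygen reinforcing terminal oxygen delivery, with no stereocentre touched (C4 is β to the new carbonyl).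

**Step 4**
Reactants: 5 (3R,4R)-7-[(tert-butyldimethylsilyl)oxy]-4-[(4-methoxybenzyl)oxy]-3-methylheptanal
Product: 6 (3R,4R)-7-[(tert-butyldimethylsilyl)oxy]-4-[(4-methoxybenzyl)oxy]-3-methyl-2-methylideneheptanal
Conditions: aq. HCHO (37%), pyrrolidine (10 mol%), propionic acid (10 mol%), iPrOH, 45 °C
Reagents that add atoms: formaldehyde, C=O
Why: organocatalytic Mannich condensation–elimination (α-methylenation of an aldehyde) at the only α-carbon, C5, which installs C6 and leaves the β-stereocentre C4 intact.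

**Step 5**
Reactants: 6 (3R,4R)-7-[(tert-butyldimethylsilyl)oxy]-4-[(4-methoxybenzyl)oxy]-3-methyl-2-methylideneheptanal
Product: 7 (3R,4R)-7-hydroxy-4-[(4-methoxybenzyl)oxy]-3-methyl-2-methylideneheptanal
Conditions: HF·pyridine, pyridine, THF, 0 °C → rt
Reagents that add atoms: none
Why: fluoride cleavage of the primary silyl ether under buffered conditions that spare the non-enolisable enal and the PMB ether.

**Step 6**
Reactants: 7 (3R,4R)-7-hydroxy-4-[(4-methoxybenzyl)oxy]-3-methyl-2-methylideneheptanal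
Product: 8 (3R,4R)-4-[(4-methoxybenzyl)oxy]-3-methyl-2-methylideneheptanedial
Conditions: TEMPO (2,2,6,6-tetramethylpiperidine-1-oxyl, cat.), PhI(OAc)2, CH2Cl2, rt
Reagents that add atoms: none
Why: oxoammonium (TEMPO) oxidation of the primary alcohol with PhI(OAc)2 as terminal oxidant, which stops at the aldehyde in the absence of water.

**Step 7**
Reactants: 8 (3R,4R)-4-[(4-methoxybenzyl)oxy]-3-methyl-2-methylideneheptanedial
Product: 9 (3R,4R,7E)-4-[(4-methoxybenzyl)oxy]-3-methyl-2-methylidene-9-oxodec-7-enal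
Conditions: Ph3P=CHC(O)CH3 (1.05 equiv), CH2Cl2, rt
Reagents that add atoms: 1-(triphenylphosphoranylidene)propan-2-one, CC(=O)C=P(c1ccccc1)(c1ccccc1)c1ccccc1
Why: Wittig olefination with the stabilised acetonyl ylide, which should react with the unhindered saturated aldehyde in preference to the conjugated, α-branched enal and give the E-enone (C7–C9 added).

**Step 8**
Reactants: 9 (3R,4R,7E)-4-[(4-methoxybenzyl)oxy]-3-methyl-2-methylidene-9-oxodec-7-enal
Product: 11 (3R,4R,5R,10S)-8-[(tert-butyldimethylsilyl)oxy]-3-[(4-methoxybenzyl)oxy]-11,12,13-trinoreremophil-8-en-14-al, via silyloxy trienal 10 (not isolated)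
Conditions: TBSOTf (1.2 equiv), Et3N (3 equiv), CH2Cl2, −78 → 0 °C; then PhMe, 60 °C
Reagents that add atoms: tert-butyldimethylsilyl trifluoromethanesulfonate, CC(C)(C)[Si](C)(C)OS(=O)(=O)C(F)(F)F
Why: Soft enolisation of the methyl ketone (α'-deprotonation) gives the 2-silyloxy-1,3-diene C7=C8(OTBS)–C9=C10, which undergoes a normal-electron-demand intramolecular Diels–Alder reaction with the 2-substituted acrolein C5(=C6H2)–C14HO; the closest known reaction type is the thermal cyclisation of (E)-1,7,9-decatrienes that carry an activated dienophile. Ring B is closed by the [4+2] cycloaddition itself (new bonds C6–C7 and C5–C10, the latter lagging), and ring A is closed by the same C5–C10 bond as the six-membered ring of the four-carbon tether C1–C4 (fused mode, chair-like). The quaternary centre C5 and the ring-fusion centre C10 are set together: the formyl group lies endo under the diene and the tether exo, which places C14 and H-10 trans (trans-decalin), and the absolute sense is relayed from C3 and C4, whose OPMB and methyl groups stay equatorial on the chair tether so that C14 ends up cis to C15. Regioselectivity is needed and is secured twice, by the tether and by the match of the large diene coefficient at C7 with the large dienophile coefficient at C6 (the 1,4 relation of C8–O and C5–CHO). Endo/exo and π-facial selectivity are needed as well and rest on the secondary-orbital preference of the formyl group and on the 1,3-diaxial penalty that the alternative chair would impose on the C3/C4 substituents. The enol ether is delivered regiodefined as C8=C9, which later directs oxygenation to C9.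

**Step 9**
Reactants: 11 (3R,4R,5R,10S)-8-[(tert-butyldimethylsilyl)oxy]-3-[(4-methoxybenzyl)oxy]-11,12,13-trinoreremophil-8-en-14-al
Product: 13 (3R,4R,5S,10S)-8-[(tert-butyldimethylsilyl)oxy]-3-[(4-methoxybenzyl)oxy]-11,12,13-trinoreremophil-8-ene, via tosylhydrazone 12 (not isolated)
Conditions: TsNHNH2, MgSO4, THF, rt; catecholborane, CHCl3, 0 °C → rt; NaOAc·3H2O, 60 °C
Reagents that add atoms: none
Why: Caglioti deoxygenation in the Kabalka variant, in which hydrazone formation, hydride transfer from catecholborane to C=N and acetate-induced loss of sulfinate and N2 from the diazene turn the neopentyl formyl group into the C14 methyl under non-acidic conditions that should leave the silyl enol ether and all stereocentres untouched (the descriptor at C5 changes only through priorities).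

**Step 10**
Reactants: 13 (3R,4R,5S,10S)-8-[(tert-butyldimethylsilyl)oxy]-3-[(4-methoxybenzyl)oxy]-11,12,13-trinoreremophil-8-ene
Product: 14 (3R,4R,5R,9S,10R)-9-[(tert-butyldimethylsilyl)oxy]-3-[(4-methoxybenzyl)oxy]-11,12,13-trinoreremophilan-8-one
Conditions: mCPBA, NaHCO3, CH2Cl2, −20 → 0 °C
Reagents that add atoms: 3-chloroperoxybenzoic acid, OOC(=O)c1cccc(Cl)c1
Why: Rubottom oxidation, in which the peracid epoxidises the electron-rich C8=C9 enol ether from the face anti to the axial C14 methyl (1,3-related to C9) and epoxide opening with 1,4-silyl migration gives the 9-silyloxy ketone with the oxygen equatorial, which is also the thermodynamically preferred epimer.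

**Step 11**
Reactants: 14 (3R,4R,5R,9S,10R)-9-[(tert-butyldimethylsilyl)oxy]-3-[(4-methoxybenzyl)oxy]-11,12,13-trinoreremophilan-8-one
Product: 16 (3R,4R,5R,7S,9S,10R)-9-[(tert-butyldimethylsilyl)oxy]-11-hydroxy-3-[(4-methoxybenzyl)oxy]eremophilan-8-one, via lithium enolate 15 (not isolated)
Conditions: LiN(iPr)2, THF, −78 °C; acetone, −78 °C; AcOH quench at −78 °C
Reagents that add atoms: acetone, CC(C)=O
Why: kinetic deprotonation should occur at the unhindered C7 methylene and not at the silyloxy-bearing C9 methine, and aldol addition of the enolate to acetone with a cold quench against retro-aldol installs C11–C13; the C7 configuration (drawn equatorial) is of no consequence because step 12 removes it.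

**Step 12**
Reactants: 16 (3R,4R,5R,7S,9S,10R)-9-[(tert-butyldimethylsilyl)oxy]-11-hydroxy-3-[(4-methoxybenzyl)oxy]eremophilan-8-one
Product: 18 (3R,4R,5R,9S,10R)-9-[(tert-butyldimethylsilyl)oxy]-3-[(4-methoxybenzyl)oxy]eremophil-7(11)-en-8-one, via tertiary mesylate 17 (not isolated)
Conditions: MsCl, Et3N, CH2Cl2, 0 °C → rt; then DBU, rt
Reagents that add atoms: none
Why: sulfene-type mesylation of the tertiary carbinol followed by E1cB elimination through the C7 enolate, the acidic C7–H directing the new alkene into conjugation as the tetrasubstituted 7(11)-isopropylidene.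

**Step 13**
Reactants: 18 (3R,4R,5R,9S,10R)-9-[(tert-butyldimethylsilyl)oxy]-3-[(4-methoxybenzyl)oxy]eremophil-7(11)-en-8-one
Product: 19 (3R,4R,5R,9S,10R)-9-[(tert-butyldimethylsilyl)oxy]-3-hydroxyeremophil-7(11)-en-8-one
Conditions: DDQ, CH2Cl2/pH 7 buffer, 0 °C
Reagents that add atoms: none
Why: oxidative cleavage of the 4-methoxybenzyl ether by DDQ and hydrolysis of the resulting oxocarbenium ion, which leaves the silyl ether, the enone and the stereocentres alone.

**Step 14**
Reactants: 20 3-methylfuran-2(5H)-one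
Product: 22 4-methoxybenzyl (Z)-4-hydroxy-2-methylbut-2-enoate, via sodium carboxylate 21 (not isolated)
Conditions: NaOH (1.0 equiv), H2O/THF, rt, evaporate; PMBCl, Bu4NI (cat.), DMF, rt
Reagents that add atoms: sodium hydroxide, [Na+].[OH-]; 4-methoxybenzyl chloride, COc1ccc(CCl)cc1
Why: hydroxide opens the butenolide by acyl–oxygen cleavage, the ring having fixed the Z geometry, and the carboxylate is then alkylated (SN2) by the benzylic chloride while the hydroxyl stays free.

**Step 15**
Reactants: 22 4-methoxybenzyl (Z)-4-hydroxy-2-methylbut-2-enoate; 23 angelic acid [(Z)-2-methylbut-2-enoic acid]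
Product: 24 4-methoxybenzyl (Z)-2-methyl-4-{[(Z)-2-methylbut-2-enoyl]oxy}but-2-enoate
Conditions: PPh3, DIAD, THF, 0 °C
Reagents that add atoms: none
Why: Mitsunobu esterification, in which the primary allylic alcohol is activated as the oxyphosphonium ion and displaced by angelate as nucleophile, so the isomerisation-prone angeloyl unit is never converted into an activated acyl species.

**Step 16**
Reactants: 24 4-methoxybenzyl (Z)-2-methyl-4-{[(Z)-2-methylbut-2-enoyl]oxy}but-2-enoate
Product: 25 (Z)-2-methyl-4-{[(Z)-2-methylbut-2-enoyl]oxy}but-2-enoic acid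
Conditions: TFA, anisole, CH2Cl2, 0 °C
Reagents that add atoms: none
Why: acidolysis of the 4-methoxybenzyl ester, with the benzylic cation trapped by anisole, should free the acid without touching either Z-enoate.

**Step 17**
Reactants: 25 (Z)-2-methyl-4-{[(Z)-2-methylbut-2-enoyl]oxy}but-2-enoic acid; 19 (3R,4R,5R,9S,10R)-9-[(tert-butyldimethylsilyl)oxy]-3-hydroxyeremophil-7(11)-en-8-one
Product: 27 (3R,4R,5R,9S,10R)-9-[(tert-butyldimethylsilyl)oxy]-8-oxoeremophil-7(11)-en-3-yl (Z)-2-methyl-4-{[(Z)-2-methylbut-2-enoyl]oxy}but-2-enoate, via mixed anhydride 26 (not isolated)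
Conditions: 2,4,6-Cl3C6H2COCl, Et3N, PhMe, rt; then 19, DMAP, PhMe, rt → 40 °C
Reagents that add atoms: none
Why: Yamaguchi esterification, in which the hindered aroyl half of the mixed anhydride directs acyl transfer from the enoyl carbonyl to the equatorial C3 hydroxyl, with retention at C3 because the C3–O bond is not broken.

**Step 18**
Reactants: 27 (3R,4R,5R,9S,10R)-9-[(tert-butyldimethylsilyl)oxy]-8-oxoeremophil-7(11)-en-3-yl (Z)-2-methyl-4-{[(Z)-2-methylbut-2-enoyl]oxy}but-2-enoate
Product: 28 (3R,4R,5R,9S,10R)-9-hydroxy-8-oxoeremophil-7(11)-en-3-yl (Z)-2-methyl-4-{[(Z)-2-methylbut-2-enoyl]oxy}but-2-enoate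
Conditions: HF·pyridine, pyridine, THF, 0 °C → rt
Reagents that add atoms: none
Why: fluoride cleavage of the secondary silyl ether under buffered, weakly acidic conditions, chosen to avoid acyl migration, α-ketol isomerisation and Z/E isomerisation of the two enoates.

**Compound list**
1 | 4-[(tert-butyldimethylsilyl)oxy]butanal | CC(C)(C)[Si](C)(C)OCCCC=O | starting material
2 | (4R,5R)-1-[(tert-butyldimethylsilyl)oxy]-5-methylhept-6-en-4-yl diisopinocampheylborinate | O([C@H](CCCO[Si](C)(C)C(C)(C)C)[C@H](C)C=C)B([C@H]1[C@H](C)[C@H]2C[C@@H](C1)C2(C)C)[C@H]1[C@H](C)[C@H]2C[C@@H](C1)C2(C)C | intermediate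
3 | (4R,5R)-1-[(tert-butyldimethylsilyl)oxy]-5-methylhept-6-en-4-ol (syn) | O[C@H](CCCO[Si](C)(C)C(C)(C)C)[C@H](C)C=C | intermediate
4 | tert-butyl{[(4R,5R)-4-[(4-methoxybenzyl)oxy]-5-methylhept-6-en-1-yl]oxy}dimethylsilane | COc1ccc(CO[C@H](CCCO[Si](C)(C)C(C)(C)C)[C@H](C)C=C)cc1 | intermediate
5 | (3R,4R)-7-[(tert-butyldimethylsilyl)oxy]-4-[(4-methoxybenzyl)oxy]-3-methylheptanal | COc1ccc(CO[C@H](CCCO[Si](C)(C)C(C)(C)C)[C@H](C)CC=O)cc1 | intermediate
6 | (3R,4R)-7-[(tert-butyldimethylsilyl)oxy]-4-[(4-methoxybenzyl)oxy]-3-methyl-2-methylideneheptanal | COc1ccc(CO[C@H](CCCO[Si](C)(C)C(C)(C)C)[C@H](C)C(=C)C=O)cc1 | intermediate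
7 | (3R,4R)-7-hydroxy-4-[(4-methoxybenzyl)oxy]-3-methyl-2-methylideneheptanal | COc1ccc(CO[C@H](CCCO)[C@H](C)C(=C)C=O)cc1 | intermediate
8 | (3R,4R)-4-[(4-methoxybenzyl)oxy]-3-methyl-2-methylideneheptanedial | COc1ccc(CO[C@H](CCC=O)[C@H](C)C(=C)C=O)cc1 | intermediate
9 | (3R,4R,7E)-4-[(4-methoxybenzyl)oxy]-3-methyl-2-methylidene-9-oxodec-7-enal | COc1ccc(CO[C@H](CC/C=C/C(C)=O)[C@H](C)C(=C)C=O)cc1 | intermediate
10 | (3R,4R,7E)-9-[(tert-butyldimethylsilyl)oxy]-4-[(4-methoxybenzyl)oxy]-3-methyl-2-methylidenedeca-7,9-dienal | COc1ccc(CO[C@H](CC/C=C/C(=C)O[Si](C)(C)C(C)(C)C)[C@H](C)C(=C)C=O)cc1 | intermediate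
11 | (3R,4R,5R,10S)-8-[(tert-butyldimethylsilyl)oxy]-3-[(4-methoxybenzyl)oxy]-11,12,13-trinoreremophil-8-en-14-al (trans-decalin; formyl on C5 cis to C15 and trans to H-10; OPMB and C15 equatorial) | COc1ccc(CO[C@@H]2CC[C@H]3C=C(O[Si](C)(C)C(C)(C)C)CC[C@]3(C=O)[C@H]2C)cc1 | intermediate
12 | (E)-N-tosylhydrazone of 11 at C14 | COc1ccc(CO[C@@H]2CC[C@H]3C=C(O[Si](C)(C)C(C)(C)C)CC[C@]3(/C=N/NS(=O)(=O)c4ccc(C)cc4)[C@H]2C)cc1 | intermediate
13 | (3R,4R,5S,10S)-8-[(tert-butyldimethylsilyl)oxy]-3-[(4-methoxybenzyl)oxy]-11,12,13-trinoreremophil-8-ene | COc1ccc(CO[C@@H]2CC[C@H]3C=C(O[Si](C)(C)C(C)(C)C)CC[C@]3(C)[C@H]2C)cc1 | intermediate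
14 | (3R,4R,5R,9S,10R)-9-[(tert-butyldimethylsilyl)oxy]-3-[(4-methoxybenzyl)oxy]-11,12,13-trinoreremophilan-8-one | COc1ccc(CO[C@@H]2CC[C@H]3[C@H](O[Si](C)(C)C(C)(C)C)C(=O)CC[C@]3(C)[C@H]2C)cc1 | intermediate
15 | lithium (3R,4R,5R,9S,10R)-9-[(tert-butyldimethylsilyl)oxy]-3-[(4-methoxybenzyl)oxy]-11,12,13-trinoreremophil-7-en-8-olate | COc1ccc(CO[C@@H]2CC[C@H]3[C@H](O[Si](C)(C)C(C)(C)C)C(O[Li])=CC[C@]3(C)[C@H]2C)cc1 | intermediate
16 | (3R,4R,5R,7S,9S,10R)-9-[(tert-butyldimethylsilyl)oxy]-11-hydroxy-3-[(4-methoxybenzyl)oxy]eremophilan-8-one | COc1ccc(CO[C@@H]2CC[C@H]3[C@H](O[Si](C)(C)C(C)(C)C)C(=O)[C@H](C(C)(C)O)C[C@]3(C)[C@H]2C)cc1 | intermediate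
17 | (3R,4R,5R,7S,9S,10R)-9-[(tert-butyldimethylsilyl)oxy]-3-[(4-methoxybenzyl)oxy]-8-oxoeremophilan-11-yl methanesulfonate | COc1ccc(CO[C@@H]2CC[C@H]3[C@H](O[Si](C)(C)C(C)(C)C)C(=O)[C@H](C(C)(C)OS(C)(=O)=O)C[C@]3(C)[C@H]2C)cc1 | intermediate
18 | (3R,4R,5R,9S,10R)-9-[(tert-butyldimethylsilyl)oxy]-3-[(4-methoxybenzyl)oxy]eremophil-7(11)-en-8-one | COc1ccc(CO[C@@H]2CC[C@H]3[C@H](O[Si](C)(C)C(C)(C)C)C(=O)C(=C(C)C)C[C@]3(C)[C@H]2C)cc1 | intermediate
19 | (3R,4R,5R,9S,10R)-9-[(tert-butyldimethylsilyl)oxy]-3-hydroxyeremophil-7(11)-en-8-one | O[C@@H]1CC[C@H]2[C@H](O[Si](C)(C)C(C)(C)C)C(=O)C(=C(C)C)C[C@]2(C)[C@H]1C | intermediate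
20 | 3-methylfuran-2(5H)-one | CC1=CCOC1=O | starting material
21 | sodium (Z)-4-hydroxy-2-methylbut-2-enoate | [Na+].OC/C=C(/C)C(=O)[O-] | intermediate
22 | 4-methoxybenzyl (Z)-4-hydroxy-2-methylbut-2-enoate | OC/C=C(/C)C(=O)OCc1ccc(OC)cc1 | intermediate
23 | angelic acid, (Z)-2-methylbut-2-enoic acid | C/C=C(/C)C(=O)O | starting material
24 | 4-methoxybenzyl (Z)-2-methyl-4-{[(Z)-2-methylbut-2-enoyl]oxy}but-2-enoate | C/C=C(/C)C(=O)OC/C=C(/C)C(=O)OCc1ccc(OC)cc1 | intermediate
25 | (Z)-2-methyl-4-{[(Z)-2-methylbut-2-enoyl]oxy}but-2-enoic acid | C/C=C(/C)C(=O)OC/C=C(/C)C(=O)O | intermediate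
26 | (Z)-2-methyl-4-{[(Z)-2-methylbut-2-enoyl]oxy}but-2-enoic 2,4,6-trichlorobenzoic anhydride | C/C=C(/C)C(=O)OC/C=C(/C)C(=O)OC(=O)c1c(Cl)cc(Cl)cc1Cl | intermediate
27 | (3R,4R,5R,9S,10R)-9-[(tert-butyldimethylsilyl)oxy]-8-oxoeremophil-7(11)-en-3-yl (Z)-2-methyl-4-{[(Z)-2-methylbut-2-enoyl]oxy}but-2-enoate | C/C=C(/C)C(=O)OC/C=C(/C)C(=O)O[C@@H]1CC[C@H]2[C@H](O[Si](C)(C)C(C)(C)C)C(=O)C(=C(C)C)C[C@]2(C)[C@H]1C | intermediate
28 | (3R,4R,5R,9S,10R)-9-hydroxy-8-oxoeremophil-7(11)-en-3-yl (Z)-2-methyl-4-{[(Z)-2-methylbut-2-enoyl]oxy}but-2-enoate (CNP0308665.1) | C/C=C(/C)C(=O)OC/C=C(/C)C(=O)O[C@@H]1CC[C@H]2[C@H](O)C(=O)C(=C(C)C)C[C@]2(C)[C@H]1C | target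

**Count**
Total steps: 18. Longest linear sequence: 15 steps (steps 1–13, 17 and 18); steps 14–16 form the side-chain branch.

**Steps most likely to fail**

Step 8. The silyl triflate may activate the free enal, so that intermolecular Mukaiyama–Michael addition and erosion of the endo (trans-fusion) preference compete with the intramolecular cycloaddition. The fallback sets out from 9 and returns at 11, replacing the Lewis-acid/thermal cycloaddition by a base-mediated anionic double Michael annulation on an ester-level acceptor. Oxidation of the enal (NaClO2, NaH2PO4, 2-methylbut-2-ene, tBuOH/H2O) should give (3R,4R,7E)-4-[(4-methoxybenzyl)oxy]-3-methyl-2-methylidene-9-oxodec-7-enoic acid F1. Methylation (Me3SiCHN2, MeOH/PhMe) gives methyl (3R,4R,7E)-4-[(4-methoxybenzyl)oxy]-3-methyl-2-methylidene-9-oxodec-7-enoate F2. Kinetic deprotonation of the methyl ketone (LiN(SiMe3)2, THF, −78 °C) should trigger Michael addition of C7 to C6 and of C5 to C10, and the resulting C8 enolate is silylated in the same flask (TBSCl, HMPA) to methyl (3R,4R,5R,10S)-8-[(tert-butyldimethylsilyl)oxy]-3-[(4-methoxybenzyl)oxy]-11,12,13-trinoreremophil-8-en-14-oate F3. Reduction of this neopentyl ester with iBu2AlH (CH2Cl2, −78 °C) should stop at aldehyde 11.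

Step 3. Markovnikov oxypalladation to the methyl ketone, or alkene migration through palladium hydride intermediates, may compete with terminal oxidation. The fallback sets out from 4 and returns at 5. Hydroboration with 9-borabicyclo[3.3.1]nonane in THF followed by NaOH/H2O2 should give (3R,4R)-7-[(tert-butyldimethylsilyl)oxy]-4-[(4-methoxybenzyl)oxy]-3-methylheptan-1-ol F4 with purely steric anti-Markovnikov control. Oxidation (TEMPO, PhI(OAc)2, CH2Cl2) then gives 5.

Step 17. The Z-configured α-methyl enoate may isomerise to the E isomer while it is held as an activated acyl species (acylpyridinium), and acylation of the hindered C3 hydroxyl may be slow. The fallback sets out from 19 and returns at 27, making the ester by C–O displacement instead of acyl activation. Oxidation with Dess–Martin periodinane should give (4R,5S,9S,10R)-9-[(tert-butyldimethylsilyl)oxy]eremophil-7(11)-ene-3,8-dione F5. Reduction with Li[HB(sec-Bu)3] (THF, −78 °C), from the face away from the axial C14 methyl, should give the axial alcohol (3S,4R,5R,9S,10R)-9-[(tert-butyldimethylsilyl)oxy]-3-hydroxyeremophil-7(11)-en-8-one F6. A Mitsunobu reaction with acid 25 (PPh3, DIAD, THF) then inverts C3 and should give 27.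

Further compounds
F1 | step 8 | (3R,4R,7E)-4-[(4-methoxybenzyl)oxy]-3-methyl-2-methylidene-9-oxodec-7-enoic acid | COc1ccc(CO[C@H](CC/C=C/C(C)=O)[C@H](C)C(=C)C(=O)O)cc1
F2 | step 8 | methyl (3R,4R,7E)-4-[(4-methoxybenzyl)oxy]-3-methyl-2-methylidene-9-oxodec-7-enoate | COc1ccc(CO[C@H](CC/C=C/C(C)=O)[C@H](C)C(=C)C(=O)OC)cc1
F3 | step 8 | methyl (3R,4R,5R,10S)-8-[(tert-butyldimethylsilyl)oxy]-3-[(4-methoxybenzyl)oxy]-11,12,13-trinoreremophil-8-en-14-oate | COc1ccc(CO[C@@H]2CC[C@H]3C=C(O[Si](C)(C)C(C)(C)C)CC[C@]3(C(=O)OC)[C@H]2C)cc1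
F4 | step 3 | (3R,4R)-7-[(tert-butyldimethylsilyl)oxy]-4-[(4-methoxybenzyl)oxy]-3-methylheptan-1-ol | COc1ccc(CO[C@H](CCCO[Si](C)(C)C(C)(C)C)[C@H](C)CCO)cc1
F5 | step 17 | (4R,5S,9S,10R)-9-[(tert-butyldimethylsilyl)oxy]eremophil-7(11)-ene-3,8-dione | O=C1CC[C@H]2[C@H](O[Si](C)(C)C(C)(C)C)C(=O)C(=C(C)C)C[C@]2(C)[C@H]1C
F6 | step 17 | (3S,4R,5R,9S,10R)-9-[(tert-butyldimethylsilyl)oxy]-3-hydroxyeremophil-7(11)-en-8-one | O[C@H]1CC[C@H]2[C@H](O[Si](C)(C)C(C)(C)C)C(=O)C(=C(C)C)C[C@]2(C)[C@H]1C
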